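**Retrosynthetic overview**
1. Target 20 ⇐ global desilylation ⇐ Heck coupling with 4-iodophenol ⇐ acrylate 17 ⇐ alcohol 15.
2. 15 ⇐ acetal 13 ⇐ oxidative ring contraction of the (R)-2-aryl-2H-chromene 11 (aryl carbon C4a shifts from C4 to C3; pyran becomes dihydrofuran; C2 relays its configuration to a trans C3).
3. 11 ⇐ enantioselective dehydrative (3+3) annulation of phenol 6 with enal 9 (forms C4–C4a and C2–O1).
4. 6 and 9 ⇐ 4-iodoguaiacol 3 (B-alkyl Suzuki with O-silyl allyl alcohol; silylation then Heck with acrolein) ⇐ catechol.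
5. Ring order: both guaiacyl benzene rings come from catechol; the 2H-pyran ring is made in step 6 and contracted to the dihydrofuran in step 7; the third benzene ring is attached last by Heck coupling.

Assumption: allyl tert-butyldiphenylsilyl ether 4 is bought as the O-protected form of allyl alcohol. The hand of the chiral acid in step 6 is confirmed in the first run, and the mirror-image acid is used if the 2S chromene forms.

Abbreviations: TBDPS = tert-butyldiphenylsilyl, TIPS = triisopropylsilyl, HTIB = PhI(OH)OTs.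

**Step 1**
Reactants: 1 catechol
Product: 2 guaiacol (2-methoxyphenol)
Conditions: MeI (1.0 equiv), K2CO3 (1.0 equiv), acetone, reflux
Reagents that add atoms: iodomethane, CI
Why: Williamson ether synthesis; with one equivalent of MeI the mono-ether is the main product, and veratrole and catechol are removed by base extraction and distillation.

**Step 2**
Reactants: 2 guaiacol
Product: 3 4-iodo-2-methoxyphenol
Conditions: NIS (1.0 equiv), TsOH·H2O (10 mol%), MeCN, 0 °C → rt
Reagents that add atoms: N-iodosuccinimide, O=C1CCC(=O)N1I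
Why: Electrophilic aromatic iodination goes para to the free OH, which is the stronger director.

**Step 3**
Reactants: 3 4-iodo-2-methoxyphenol; 4 allyl tert-butyldiphenylsilyl ether
Product: 6 4-[3-(tert-butyldiphenylsilyloxy)propyl]-2-methoxyphenol, via 9-alkyl-9-BBN borane 5 (not isolated)
Conditions: 4 (1.3 equiv), 9-BBN-H (1.35 equiv), THF, 0 °C → rt; then 3, PdCl2(dppf) (3 mol%), 3 M aq K3PO4 (3.5 equiv), DMF, 50 °C
Reagents that add atoms: none
Why: B-alkyl Suzuki–Miyaura coupling; 9-BBN hydroborates the terminal alkene anti-Markovnikov and the primary alkylborane couples with the aryl iodide, the free phenol being tolerated with extra base.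

**Step 4**
Reactants: 3 4-iodo-2-methoxyphenol
Product: 7 (4-iodo-2-methoxyphenoxy)triisopropylsilane
Conditions: TIPSCl (1.2 equiv), imidazole (2.5 equiv), DMF, rt
Reagents that add atoms: triisopropylsilyl chloride, CC(C)[Si](Cl)(C(C)C)C(C)C
Why: Imidazole-mediated O-silylation; the aryl TIPS ether masks the phenol against the later iodine(III) oxidant and acid.

**Step 5**
Reactants: 7 (4-iodo-2-methoxyphenoxy)triisopropylsilane; 8 acrolein
Product: 9 (E)-3-[3-methoxy-4-(triisopropylsilyloxy)phenyl]prop-2-enal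
Conditions: 8 (2 equiv), Pd(OAc)2 (3 mol%), Bu4NCl (1 equiv), NaHCO3 (2.5 equiv), DMF, 45 °C
Reagents that add atoms: none
Why: Mizoroki–Heck reaction under ligand-free phase-transfer (Jeffery) conditions; syn insertion and β-hydride elimination give the E-enal, and the mild base leaves the aryl silyl ether intact.

**Step 6**
Reactants: 6 4-[3-(tert-butyldiphenylsilyloxy)propyl]-2-methoxyphenol; 9 (E)-3-[3-methoxy-4-(triisopropylsilyloxy)phenyl]prop-2-enal
Product: 11 (2R)-8-methoxy-2-[3-methoxy-4-(triisopropylsilyloxy)phenyl]-6-[3-(tert-butyldiphenylsilyloxy)propyl]-2H-chromene, via 4-styryl-1,3,2-benzodioxaborinine 10 (not isolated)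
Conditions: 9 (1.2 equiv), C6F5B(OH)2 (20 mol%), (R)-3,3'-bis(2,4,6-triisopropylphenyl)-H8-BINOL N-triflylphosphoramide (5 mol%), 5 Å MS, PhMe, 0 → 20 °C; Et3N quench
Reagents that add atoms: none
Why: Proposed new method: an enantioselective dehydrative (3+3) annulation of a free phenol with a cinnamaldehyde under relay catalysis — C6F5B(OH)2 tethers the phenol oxygen and the aldehyde so that C–C bond formation occurs only at the ortho carbon and the carbonyl carbon (giving 10), the chiral N-triflylphosphoramide then ionises the benzylic C4–O bond of 10 at 20 °C (where thermal release of a free o-quinone methide is negligible) to a 1,3-diarylallyl cation held as a hydrogen-bonded contact ion pair with the chiral anion, and C2–O ring closure inside this pair sets the C2 stereocentre (2R); the closest known reaction types are the racemic arylboronic acid/Brønsted acid co-catalysed phenol–enal chromene synthesis and the chiral N-triflylphosphoramide-catalysed intramolecular allylic etherification of 2-hydroxyaryl allylic alcohols through contact ion pairs (shown for 4-aryl-substituted cases).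

**Step 7**
Reactants: 11 (2R)-8-methoxy-2-[3-methoxy-4-(triisopropylsilyloxy)phenyl]-6-[3-(tert-butyldiphenylsilyloxy)propyl]-2H-chromene
Product: 13 (2R,3R)-3-(dimethoxymethyl)-7-methoxy-2-[3-methoxy-4-(triisopropylsilyloxy)phenyl]-5-[3-(tert-butyldiphenylsilyloxy)propyl]-2,3-dihydrobenzofuran (2,3-trans), via 3-iodanyl-4-methoxychroman 12 (not isolated)
Conditions: HTIB (1.1 equiv), MeOH, −30 → 0 °C, 30 min; NaHCO3 quench
Reagents that add atoms: methanol, CO
Why: Hypervalent-iodine oxidative ring contraction (semipinacol-type 1,2-aryl shift); the iodane adds to C3 anti to the 2-aryl group with MeOH capture at the benzylic C4, then C4a migrates from C4 to C3 with inversion as PhI leaves, which gives the trans C3 centre from C2 and an oxocarbenium ion trapped as the dimethyl acetal.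

**Step 8**
Reactants: 13 (2R,3R)-3-(dimethoxymethyl)-7-methoxy-2-[3-methoxy-4-(triisopropylsilyloxy)phenyl]-5-[3-(tert-butyldiphenylsilyloxy)propyl]-2,3-dihydrobenzofuran
Product: 15 [(2R,3S)-7-methoxy-2-[3-methoxy-4-(triisopropylsilyloxy)phenyl]-5-[3-(tert-butyldiphenylsilyloxy)propyl]-2,3-dihydrobenzofuran-3-yl]methanol, via dihydrobenzofuran-3-carbaldehyde 14 (not isolated)
Conditions: 2 M aq HCl/THF (1:5), 0 °C → rt; then NaHCO3 to pH 7, NaBH4, MeOH, 0 °C
Reagents that add atoms: water, O
Why: Acetal hydrolysis followed by NaBH4 reduction in the same flask; the trans aldehyde is the thermodynamic epimer and is reduced before retro-oxa-Michael opening can occur, and both silyl ethers tolerate the dilute acid.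

**Step 9**
Reactants: 15 [(2R,3S)-7-methoxy-2-[3-methoxy-4-(triisopropylsilyloxy)phenyl]-5-[3-(tert-butyldiphenylsilyloxy)propyl]-2,3-dihydrobenzofuran-3-yl]methanol; 16 acryloyl chloride
Product: 17 [(2R,3S)-7-methoxy-2-[3-methoxy-4-(triisopropylsilyloxy)phenyl]-5-[3-(tert-butyldiphenylsilyloxy)propyl]-2,3-dihydrobenzofuran-3-yl]methyl prop-2-enoate
Conditions: 16 (1.2 equiv), Et3N (1.5 equiv), CH2Cl2, −20 → 0 °C
Reagents that add atoms: none
Why: O-acylation of the only free hydroxyl group with an acid chloride; no stereocentre is touched.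

**Step 10**
Reactants: 17 [(2R,3S)-7-methoxy-2-[3-methoxy-4-(triisopropylsilyloxy)phenyl]-5-[3-(tert-butyldiphenylsilyloxy)propyl]-2,3-dihydrobenzofuran-3-yl]methyl prop-2-enoate; 18 4-iodophenol
Product: 19 [(2R,3S)-7-methoxy-2-[3-methoxy-4-(triisopropylsilyloxy)phenyl]-5-[3-(tert-butyldiphenylsilyloxy)propyl]-2,3-dihydrobenzofuran-3-yl]methyl (E)-3-(4-hydroxyphenyl)prop-2-enoate
Conditions: 18 (1.2 equiv), Pd(OAc)2 (5 mol%), P(o-tol)3 (10 mol%), Et3N (3 equiv), MeCN, 80 °C
Reagents that add atoms: none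
Why: Mizoroki–Heck arylation of the acrylate gives the E-cinnamate directly, and free 4-iodophenol is a standard partner under these conditions.

**Step 11**
Reactants: 19 [(2R,3S)-7-methoxy-2-[3-methoxy-4-(triisopropylsilyloxy)phenyl]-5-[3-(tert-butyldiphenylsilyloxy)propyl]-2,3-dihydrobenzofuran-3-yl]methyl (E)-3-(4-hydroxyphenyl)prop-2-enoate
Product: 20 [(2R,3S)-2-(4-hydroxy-3-methoxyphenyl)-5-(3-hydroxypropyl)-7-methoxy-2,3-dihydrobenzofuran-3-yl]methyl (E)-3-(4-hydroxyphenyl)prop-2-enoate (CNP0202924.1)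
Conditions: TBAF (3 equiv), AcOH (3 equiv), THF, 0 °C → rt
Reagents that add atoms: none
Why: Fluoride desilylation buffered with acetic acid removes the aryl TIPS and the primary TBDPS ether in one operation without touching the cinnamate ester or the benzylic ether.

**Compound list**
1 | catechol (benzene-1,2-diol) | Oc1ccccc1O | starting material
2 | guaiacol (2-methoxyphenol) | COc1ccccc1O | intermediate
3 | 4-iodo-2-methoxyphenol | COc1cc(I)ccc1O | intermediate
4 | allyl tert-butyldiphenylsilyl ether | C=CCO[Si](c1ccccc1)(c1ccccc1)C(C)(C)C | starting material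
5 | 9-[3-(tert-butyldiphenylsilyloxy)propyl]-9-borabicyclo[3.3.1]nonane | CC(C)(C)[Si](OCCCB1C2CCCC1CCC2)(c1ccccc1)c1ccccc1 | intermediate (not isolated)
6 | 4-[3-(tert-butyldiphenylsilyloxy)propyl]-2-methoxyphenol | COc1cc(CCCO[Si](c2ccccc2)(c2ccccc2)C(C)(C)C)ccc1O | intermediate
7 | (4-iodo-2-methoxyphenoxy)triisopropylsilane | COc1cc(I)ccc1O[Si](C(C)C)(C(C)C)C(C)C | intermediate
8 | acrolein (prop-2-enal) | C=CC=O | starting material
9 | (E)-3-[3-methoxy-4-(triisopropylsilyloxy)phenyl]prop-2-enal | COc1cc(/C=C/C=O)ccc1O[Si](C(C)C)(C(C)C)C(C)C | intermediate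
10 | 8-methoxy-2-(pentafluorophenyl)-6-[3-(TBDPS-oxy)propyl]-4-{(E)-2-[3-methoxy-4-(TIPS-oxy)phenyl]ethenyl}-4H-1,3,2-benzodioxaborinine (either configuration at C4) | COc1cc(CCCO[Si](c2ccccc2)(c2ccccc2)C(C)(C)C)cc2c1OB(c1c(F)c(F)c(F)c(F)c1F)OC2/C=C/c1ccc(O[Si](C(C)C)(C(C)C)C(C)C)c(OC)c1 | intermediate (not isolated)
11 | (2R)-8-methoxy-2-[3-methoxy-4-(triisopropylsilyloxy)phenyl]-6-[3-(tert-butyldiphenylsilyloxy)propyl]-2H-chromene | COc1cc([C@@H]2Oc3c(OC)cc(CCCO[Si](c4ccccc4)(c4ccccc4)C(C)(C)C)cc3C=C2)ccc1O[Si](C(C)C)(C(C)C)C(C)C | intermediate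
12 | (2S,3R,4S)-4-methoxy-3-[phenyl(tosyloxy)-λ3-iodanyl] adduct of chromene 11 (iodanyl trans to the 2-aryl group and trans to 4-OMe; C2 spatially unchanged from 11) | COc1cc([C@@H]2Oc3c(OC)cc(CCCO[Si](c4ccccc4)(c4ccccc4)C(C)(C)C)cc3[C@H](OC)[C@H]2I(OS(=O)(=O)c2ccc(C)cc2)c2ccccc2)ccc1O[Si](C(C)C)(C(C)C)C(C)C | intermediate (not isolated)
13 | (2R,3R)-3-(dimethoxymethyl)-7-methoxy-2-[3-methoxy-4-(triisopropylsilyloxy)phenyl]-5-[3-(tert-butyldiphenylsilyloxy)propyl]-2,3-dihydrobenzofuran (trans) | COc1cc([C@@H]2Oc3c(OC)cc(CCCO[Si](c4ccccc4)(c4ccccc4)C(C)(C)C)cc3[C@H]2C(OC)OC)ccc1O[Si](C(C)C)(C(C)C)C(C)C | intermediate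
14 | (2R,3R)-7-methoxy-2-[3-methoxy-4-(triisopropylsilyloxy)phenyl]-5-[3-(tert-butyldiphenylsilyloxy)propyl]-2,3-dihydrobenzofuran-3-carbaldehyde (trans) | COc1cc([C@@H]2Oc3c(OC)cc(CCCO[Si](c4ccccc4)(c4ccccc4)C(C)(C)C)cc3[C@H]2C=O)ccc1O[Si](C(C)C)(C(C)C)C(C)C | intermediate (not isolated)
15 | [(2R,3S)-7-methoxy-2-[3-methoxy-4-(triisopropylsilyloxy)phenyl]-5-[3-(tert-butyldiphenylsilyloxy)propyl]-2,3-dihydrobenzofuran-3-yl]methanol (trans) | COc1cc([C@@H]2Oc3c(OC)cc(CCCO[Si](c4ccccc4)(c4ccccc4)C(C)(C)C)cc3[C@H]2CO)ccc1O[Si](C(C)C)(C(C)C)C(C)C | intermediate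
16 | acryloyl chloride | C=CC(=O)Cl | starting material
17 | [(2R,3S)-7-methoxy-2-[3-methoxy-4-(triisopropylsilyloxy)phenyl]-5-[3-(tert-butyldiphenylsilyloxy)propyl]-2,3-dihydrobenzofuran-3-yl]methyl prop-2-enoate | COc1cc([C@@H]2Oc3c(OC)cc(CCCO[Si](c4ccccc4)(c4ccccc4)C(C)(C)C)cc3[C@H]2COC(=O)C=C)ccc1O[Si](C(C)C)(C(C)C)C(C)C | intermediate
18 | 4-iodophenol | Oc1ccc(I)cc1 | starting material
19 | [(2R,3S)-7-methoxy-2-[3-methoxy-4-(triisopropylsilyloxy)phenyl]-5-[3-(tert-butyldiphenylsilyloxy)propyl]-2,3-dihydrobenzofuran-3-yl]methyl (E)-3-(4-hydroxyphenyl)prop-2-enoate | COc1cc([C@@H]2Oc3c(OC)cc(CCCO[Si](c4ccccc4)(c4ccccc4)C(C)(C)C)cc3[C@H]2COC(=O)/C=C/c2ccc(O)cc2)ccc1O[Si](C(C)C)(C(C)C)C(C)C | intermediate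
20 | [(2R,3S)-2-(4-hydroxy-3-methoxyphenyl)-5-(3-hydroxypropyl)-7-methoxy-2,3-dihydrobenzofuran-3-yl]methyl (E)-3-(4-hydroxyphenyl)prop-2-enoate | COc1cc([C@@H]2Oc3c(OC)cc(CCCO)cc3[C@H]2COC(=O)/C=C/c2ccc(O)cc2)ccc1O | target

**Totals**
Total step count: 11.
Longest linear sequence: 10 steps (1 → 2 → 3 → 7 → 9 → 11 → 13 → 15 → 17 → 19 → 20).

**Three steps most likely to fail**

Step 6 (the proposed new annulation). Risks are conjugate C-alkylation, low enantioselectivity, and acid-mediated erosion of the C2 centre in the electron-rich product. The fallback uses known chemistry, sets out from 6 (with 9 as before) and comes back at 11. Magnesium-mediated ortho-formylation of 6 (MgCl2, Et3N, paraformaldehyde, MeCN, reflux) gives 2-hydroxy-3-methoxy-5-[3-(tert-butyldiphenylsilyloxy)propyl]benzaldehyde F1. The established aminocatalytic oxa-Michael/aldol condensation of F1 with 9 (diphenylprolinol trimethylsilyl ether 20 mol%, 2-nitrobenzoic acid, toluene, rt; catalyst enantiomer chosen for 2S) gives (2S)-8-methoxy-2-[3-methoxy-4-(triisopropylsilyloxy)phenyl]-6-[3-(tert-butyldiphenylsilyloxy)propyl]-2H-chromene-3-carbaldehyde F2. Tsuji–Wilkinson decarbonylation (RhCl(PPh3)3, toluene, 110 °C) removes the formyl group and gives 11; the descriptor changes from S to R only through the priority rules, not in space.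

Step 7 (oxidative ring contraction). Risks are oxidation of the electron-rich rings, competing migration of the 2-aryl group or the ring oxygen, and acid damage from the TsOH released. The fallback sets out from 11 and comes back at 13 by splitting the event into two steps. Bromo-methoxylation (NBS, MeOH, −20 °C; bromonium anti to the 2-aryl group, MeOH opening at the benzylic C4) gives (2S,3R,4S)-3-bromo-4,8-dimethoxy-2-[3-methoxy-4-(triisopropylsilyloxy)phenyl]-6-[3-(tert-butyldiphenylsilyloxy)propyl]chroman F3. Silver-assisted semipinacol rearrangement (AgBF4, solid NaHCO3, MeOH, 0 °C → rt) then drives the same C4a shift under non-oxidising conditions and gives 13.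

Step 5 (Heck reaction with acrolein). Risks are acrolein polymerisation and double arylation. The fallback sets out from 7 and comes back at 9 by building the enal as C1 + C2. Iodine–magnesium exchange and formylation (iPrMgCl·LiCl, THF, −20 °C; then DMF) give 3-methoxy-4-(triisopropylsilyloxy)benzaldehyde F4. Wittig olefination with (triphenylphosphoranylidene)acetaldehyde (1.05 equiv, toluene, 80 °C) gives the E-enal 9.

**Further compounds**
F1 | step 6 | 2-hydroxy-3-methoxy-5-[3-(tert-butyldiphenylsilyloxy)propyl]benzaldehyde | COc1cc(CCCO[Si](c2ccccc2)(c2ccccc2)C(C)(C)C)cc(C=O)c1O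
F2 | step 6 | (2S)-8-methoxy-2-[3-methoxy-4-(triisopropylsilyloxy)phenyl]-6-[3-(tert-butyldiphenylsilyloxy)propyl]-2H-chromene-3-carbaldehyde | COc1cc([C@@H]2Oc3c(OC)cc(CCCO[Si](c4ccccc4)(c4ccccc4)C(C)(C)C)cc3C=C2C=O)ccc1O[Si](C(C)C)(C(C)C)C(C)C
F3 | step 7 | (2S,3R,4S)-3-bromo-4,8-dimethoxy-2-[3-methoxy-4-(triisopropylsilyloxy)phenyl]-6-[3-(tert-butyldiphenylsilyloxy)propyl]chroman | COc1cc([C@@H]2Oc3c(OC)cc(CCCO[Si](c4ccccc4)(c4ccccc4)C(C)(C)C)cc3[C@H](OC)[C@H]2Br)ccc1O[Si](C(C)C)(C(C)C)C(C)C
F4 | step 5 | 3-methoxy-4-(triisopropylsilyloxy)benzaldehyde | COc1cc(C=O)ccc1O[Si](C(C)C)(C(C)C)C(C)C
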